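The numbers in the tables come from a simulation from invented constants.

In equivalents of coupling partner, a target costs more than one, if, as I assume, each idle adduct is a target holding a second partner. Sunday's reading at 6.00 h gives

price = 1 + idle adduct / target = 1.90

This is the partner price, the equivalents of coupling partner spent per equivalent of target counted, idle adduct included. The solid substrate looks like the limiting reagent, yet at this price 1.50 equiv of partner pays for 78.9 % of the charge.

| flask | solid substrate | coupling partner | remark | time |
|---|---|---|---|---|
| Tuesday's | 0.10 M | 1.5 equiv | run made earlier |  |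
| Sunday's | 0.16 M | 1.5 equiv | run made earlier |  |
| flask | 0.074 M | 1.50 equiv |  | 6.0 h |
- Tuesday's (time / h: target / %, idle adduct / %): 0.500: 1.4, 1.8; 0.833: 3.7, 3.0; 1.33: 7.5, 7.3; 2.00: 14.8, 13.1; 3.00: 23.9, 21.7; 5.00: 38.8, 34.4; 8.00: 48.8, 39.8
- Sunday's (time / h: target / %, idle adduct / %): 1.00: 5.2, 4.6; 2.00: 12.9, 11.8; 3.00: 22.0, 20.4; 4.00: 29.6, 27.3; 5.00: 36.5, 32.9; 6.00: 41.6, 37.4; 8.00: 49.3, 43.7

(each reading ± 0.3 percentage points)
1. amount of target and idle adduct together at 6.0 h, in percent of the solid substrate charged
2. concentration of dissolved substrate in solution at 6.0 h, in percent of saturation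
- for target the idle adduct is counted in
- as a solid, counted per litre of solution: solid substrate
- at the start none of the solid substrate is in solution
- dissolved substrate means what is dissolved; the solid is not counted in it

The percentages shift little with the charge (38.8 % on Tuesday, 36.5 % on Sunday, both at 5.00 h), so I carry Tuesday's run to this flask. Its last interval gives the gain per hour per equivalent of free partner:

gain = 0.0499 h⁻¹

Starting from 38.8 %, I go to 6.0 h on the free partner at the start of that hour, then again on its mean:

first round: 42.6 %
next round: 42.4 %

The ledger closes with 46.3 % of the partner free. I read no saturation concentration off these readings, so I commit to no figure for it.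

The forecast gives 42 % (37 % to 47 %) and 40 % of saturation (20 % to 70 %), on “the same absolute dissolved concentration, capped near saturation”. The flask gives 42.9 % and 50.2 %.

    solid substrate ⇌ dissolved substrate, rate k1*(cs1 - [dissolved substrate]) while solid is left; crystals form when [dissolved substrate] > cs1 (solubility = 0.0590 M, k = 1.39 × 10⁻⁴ s⁻¹)
    dissolved substrate + coupling partner → target (k = 8.92 × 10⁻⁴ M⁻¹ s⁻¹)
    dissolved substrate + target → side product (k = 0.00263 M⁻¹ s⁻¹)
    target ⇌ isomer of the product (K = 0.779, k = 1.45 × 10⁻⁴ s⁻¹)
    coupling partner + target ⇌ idle adduct, settled at all times (K = 100 M⁻¹)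

In this flask at 1.75 h, dissolved substrate goes to target 35 times as fast as to side product. Yet at 6.0 h its partner price is 1.82 and 41 % of its partner is free, against my 46.3 %, with 12.7 % side product and 4.35 % isomer of the product outside the price. The neighbour charged with 6.00 equiv, at its 94.8 %, should keep 70.0 % of its partner at my price, and it keeps 68 %.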